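**Retrosynthetic overview**
- The depside ester (ring A acyl carbon to the ring B C4 oxygen) is cut last, giving a ring B phenol and 3-formyl-2,4-dimethoxy-5,6-dimethylbenzoic acid. The three phenols that sit ortho to a carbonyl group travel as methyl ethers and are freed together at the end with BCl3.
- The route rests on the hexasubstituted ring B (C1 CO2Me, C2 Me, C3 Me, C4 O-acyl, C5 Me, C6 OH). It is cut across C2–C3 and C4–C5 into a four-carbon piece C5–C6–C1–C2, a 4-methoxy-3,6-dimethyl-2-pyrone-5-carboxylate whose lactone bridge leaves as CO2, and a two-carbon piece C3–C4, 1-(triisopropylsilyloxy)propyne.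
- The pyrone comes from methyl acetoacetate and methylmalonyl dichloride followed by O-methylation. The siloxyalkyne comes from ethyl acetate by ester homologation to the ynolate and O-silylation.
- Ring A is bought as an arene (2,4-dimethoxy-6-methylbenzaldehyde) and elaborated by deoxygenation, ortho-lithiation/formylation between the methoxy groups, bromination of the last ring position, acetal protection and carboxylation.
- Ring order: ring B is the only ring made (pyrone, then benzene by cycloaddition and loss of CO2); the rings are joined by esterification and then demethylated.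

Key step: step 5

Remark: the target has no stereocentre, so no stereocontrol is needed. The ynolate is drawn from ethyl acetate because the homologation adds one carbon, and the depside ester is closed through the mixed trifluoroacetic anhydride of the ring A acid, since a doubly ortho-substituted acid reacts best through its acylium ion.

**Route**

Step 1
Reactants: 1 methylmalonic acid
Product: 2 methylmalonyl dichloride (2-methylpropanedioyl dichloride)
Conditions: SOCl2 (neat), 55 °C; distillation under reduced pressure
Reagents that add atoms: thionyl chloride, O=S(Cl)Cl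
Why: Standard conversion of a carboxylic acid into its acid chloride with thionyl chloride; SO2 and HCl leave as gases and the volatile dichloride is purified by distillation.

Step 2
Reactants: 2 methylmalonyl dichloride; 3 methyl acetoacetate
Product: 5 methyl 4-hydroxy-3,6-dimethyl-2-oxo-2H-pyran-5-carboxylate, via C-acylated acid chloride 4 (not isolated)
Conditions: toluene, 23 → 90 °C, N2 sweep to carry off HCl
Reagents that add atoms: none
Why: Double acylation of a β-keto ester by a malonyl dichloride (C-acylation at the active methylene, then lactonisation through the ketone enol oxygen) is an established entry to 5-alkoxycarbonyl-4-hydroxy-6-methyl-2-pyrones; the malonyl unit is symmetric, so only one pyrone can form and its methyl group ends at C3.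

Step 3
Reactants: 5 methyl 4-hydroxy-3,6-dimethyl-2-oxo-2H-pyran-5-carboxylate
Product: 6 methyl 4-methoxy-3,6-dimethyl-2-oxo-2H-pyran-5-carboxylate
Conditions: Me2SO4, K2CO3, acetone, reflux
Reagents that add atoms: dimethyl sulfate, COS(=O)(=O)OC
Why: Williamson-type O-methylation of the acidic vinylogous carboxylic acid; the hard methylating agent should alkylate the C4 oxygen rather than the already substituted C3, giving the 4-methoxy-2-pyrone.

Step 4
Reactants: 7 ethyl acetate
Product: 10 triisopropyl(prop-1-yn-1-yloxy)silane, via lithium dibromoenolate 8 (not isolated), via lithium propynolate 9 (not isolated)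
Conditions: CH2Br2, lithium 2,2,6,6-tetramethylpiperidide (from the amine and n-BuLi), THF, −78 °C; n-BuLi, −78 → 23 °C; TIPSOTf, −78 → 0 °C
Reagents that add atoms: dibromomethane, BrCBr; triisopropylsilyl trifluoromethanesulfonate, CC(C)[Si](OS(=O)(=O)C(F)(F)F)(C(C)C)C(C)C
Why: Kowalski ester homologation: dibromomethyllithium adds to the ester, the dibromo ketone enolate 8 undergoes bromine–lithium exchange and a 1,2-methyl shift of the carbenoid to ynolate 9, and the bulky silyl triflate should capture the ynolate on oxygen rather than on carbon.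

Step 5
Reactants: 6 methyl 4-methoxy-3,6-dimethyl-2-oxo-2H-pyran-5-carboxylate; 10 triisopropyl(prop-1-yn-1-yloxy)silane
Product: 12 methyl 2-methoxy-3,5,6-trimethyl-4-[(triisopropylsilyl)oxy]benzoate, via bridged lactone 11 (not isolated)
Conditions: 10 (2 equiv), toluene, 110 °C, sealed tube
Reagents that add atoms: none
Why: Proposed new method: the electron-poor diene of 6 (C3=C4–C5=C6, lowered by the C5 ester and the lactone carbonyl) and the electron-rich alkyne 10 should combine in an inverse-demand (4+2) cycloaddition that is strongly asynchronous, the methyl-bearing alkyne carbon bonding first to pyrone C6 and the silyloxy-bearing carbon then to pyrone C3, to give the bridged lactone 11, which loses CO2 by retro-(4+2) at the reaction temperature and so arrives directly as the benzene ring. The closest known reaction type is the cycloaddition of 2-pyrone-5-carboxylates with ynamines and alkoxyalkynes followed by decarboxylation, which has not been shown for a fully substituted 4-alkoxypyrone or for a silyl ynol ether. Ring B is closed as a six-membered carbocycle by an intermolecular (4+2) cycloaddition in which both new bonds (ring B C2–C3 and C5–C4) form in the one operation. No stereocentre survives, because the two bridgehead carbons of racemic 11 become planar on loss of CO2. The step needs regioselectivity, and both partners agree on it: pyrone C6 is the electrophilic β-carbon of the C5 acrylate and pairs with the nucleophilic methyl-bearing carbon of the ynol ether, while pyrone C3, the enol-ether carbon α to the lactone carbonyl, pairs with the ketenium-like oxygen-bearing carbon, so that the silyl ether lands para to the ester and the methyl ether ortho to it. Periselectivity over (2+2) addition is expected from the ring-locked s-cis diene, and the triisopropylsilyl group is chosen to slow the thermal 1,3-silyl shift of 10 to a silylketene.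

Step 6
Reactants: 12 methyl 2-methoxy-3,5,6-trimethyl-4-[(triisopropylsilyl)oxy]benzoate
Product: 13 methyl 4-hydroxy-2-methoxy-3,5,6-trimethylbenzoate
Conditions: Bu4NF, AcOH, THF, 0 → 23 °C
Reagents that add atoms: none
Why: Fluoride-mediated cleavage of an aryl silyl ether; buffering with acetic acid should leave the methyl ester and the methyl ether untouched and exposes only the oxygen that will carry the depside ester.

Step 7
Reactants: 14 2,4-dimethoxy-6-methylbenzaldehyde
Product: 16 1,5-dimethoxy-2,3-dimethylbenzene, via hydrazone 15 (not isolated)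
Conditions: N2H4·H2O, KOH, diethylene glycol, 130 → 195 °C
Reagents that add atoms: none
Why: Wolff–Kishner reduction (Huang-Minlon variant) of an electron-rich aryl aldehyde through its hydrazone to the methyl group; aryl methyl ethers should tolerate the hot base.

Step 8
Reactants: 16 1,5-dimethoxy-2,3-dimethylbenzene
Product: 19 2,6-dimethoxy-3,4-dimethylbenzaldehyde, via aryllithium 17 (not isolated), via lithium hemiaminal alkoxide 18 (not isolated)
Conditions: n-BuLi, TMEDA, THF, 0 °C; DMF, −78 → 23 °C; aq. HCl
Reagents that add atoms: N,N-dimethylformamide, CN(C)C=O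
Why: Directed ortho-metalation, in which the ring C–H flanked by two methoxy groups is by far the most acidic, followed by formylation of the aryllithium with DMF.

Step 9
Reactants: 19 2,6-dimethoxy-3,4-dimethylbenzaldehyde
Product: 20 3-bromo-2,6-dimethoxy-4,5-dimethylbenzaldehyde
Conditions: NBS, MeCN, 0 → 23 °C, dark
Reagents that add atoms: N-bromosuccinimide, O=C1CCC(=O)N1Br
Why: Electrophilic aromatic bromination at the single remaining ring C–H, which is ortho to one methoxy group, para to the other and meta to the formyl group; polar conditions in the dark should suppress benzylic bromination.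

Step 10
Reactants: 20 3-bromo-2,6-dimethoxy-4,5-dimethylbenzaldehyde
Product: 21 2-(3-bromo-2,6-dimethoxy-4,5-dimethylphenyl)-1,3-dioxolane
Conditions: HOCH2CH2OH, TsOH·H2O (cat.), toluene, reflux, Dean–Stark trap
Reagents that add atoms: ethylene glycol, OCCO
Why: Acid-catalysed acetalisation with azeotropic removal of water masks the aldehyde for the organolithium step.

Step 11
Reactants: 21 2-(3-bromo-2,6-dimethoxy-4,5-dimethylphenyl)-1,3-dioxolane
Product: 24 3-formyl-2,4-dimethoxy-5,6-dimethylbenzoic acid, via aryllithium 22 (not isolated), via dioxolane acid 23 (not isolated)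
Conditions: n-BuLi, THF, −78 °C; CO2; then 2 M HCl, THF, 23 °C
Reagents that add atoms: carbon dioxide, O=C=O; water, O
Why: Bromine–lithium exchange at low temperature, carboxylation of the aryllithium with CO2, and acid hydrolysis of the electron-rich aryl dioxolane in the work-up should release the acid and the aldehyde together.

Step 12
Reactants: 13 methyl 4-hydroxy-2-methoxy-3,5,6-trimethylbenzoate; 24 3-formyl-2,4-dimethoxy-5,6-dimethylbenzoic acid
Product: 26 methyl 4-[(3-formyl-2,4-dimethoxy-5,6-dimethylbenzoyl)oxy]-2-methoxy-3,5,6-trimethylbenzoate, via mixed anhydride 25 (not isolated)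
Conditions: (CF3CO)2O, toluene, 0 °C (24 first), then 13, 0 → 23 °C
Reagents that add atoms: none
Why: Esterification through the mixed trifluoroacetic anhydride, the usual way to close hindered depside esters: the doubly ortho-substituted, methoxy-stabilised acid ionises to a linear acylium ion that the hindered phenol can capture without a crowded tetrahedral intermediate.

Step 13
Reactants: 26 methyl 4-[(3-formyl-2,4-dimethoxy-5,6-dimethylbenzoyl)oxy]-2-methoxy-3,5,6-trimethylbenzoate
Product: 28 pseudocyphellarin A, via tris(dichloroboryl) ether 27 (not isolated)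
Conditions: BCl3 (excess), CH2Cl2, −78 → 0 °C; aqueous work-up
Reagents that add atoms: none
Why: Chelation-assisted aryl methyl ether cleavage with BCl3: each of the three methyl ethers lies ortho to a carbonyl group (ring B C6 to the methyl ester, ring A C2 to the depside carbonyl and the aldehyde, ring A C4 to the aldehyde) and should be cleaved through a six-membered boron chelate, while both esters and the aldehyde are expected to survive at low temperature.

**Compound list**
1 | methylmalonic acid | CC(C(=O)O)C(=O)O | starting material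
2 | methylmalonyl dichloride | CC(C(=O)Cl)C(=O)Cl | intermediate
3 | methyl acetoacetate | COC(=O)CC(C)=O | starting material
4 | methyl 2-acetyl-5-chloro-4-methyl-3,5-dioxopentanoate (C-acylated acid chloride, mixture of stereoisomers, not isolated) | COC(=O)C(C(C)=O)C(=O)C(C)C(=O)Cl | intermediate
5 | methyl 4-hydroxy-3,6-dimethyl-2-oxo-2H-pyran-5-carboxylate | COC(=O)C1=C(C)OC(=O)C(C)=C1O | intermediate
6 | methyl 4-methoxy-3,6-dimethyl-2-oxo-2H-pyran-5-carboxylate | COC(=O)C1=C(C)OC(=O)C(C)=C1OC | intermediate
7 | ethyl acetate | CCOC(C)=O | starting material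
8 | lithium 1,1-dibromoprop-1-en-2-olate (not isolated) | [Li+].CC([O-])=C(Br)Br | intermediate
9 | lithium prop-1-yn-1-olate (not isolated) | [Li+].CC#C[O-] | intermediate
10 | triisopropyl(prop-1-yn-1-yloxy)silane | CC#CO[Si](C(C)C)(C(C)C)C(C)C | intermediate
11 | methyl 8-methoxy-1,4,6-trimethyl-3-oxo-5-[(triisopropylsilyl)oxy]-2-oxabicyclo[2.2.2]octa-5,7-diene-7-carboxylate (bridged lactone, racemic, not isolated) | O=C1OC2(C)C(C(=O)OC)=C(OC)C1(C)C(O[Si](C(C)C)(C(C)C)C(C)C)=C2C | intermediate
12 | methyl 2-methoxy-3,5,6-trimethyl-4-[(triisopropylsilyl)oxy]benzoate | COC(=O)c1c(C)c(C)c(O[Si](C(C)C)(C(C)C)C(C)C)c(C)c1OC | intermediate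
13 | methyl 4-hydroxy-2-methoxy-3,5,6-trimethylbenzoate | COC(=O)c1c(C)c(C)c(O)c(C)c1OC | intermediate
14 | 2,4-dimethoxy-6-methylbenzaldehyde | COc1cc(C)c(C=O)c(OC)c1 | starting material
15 | (E)-(2,4-dimethoxy-6-methylbenzylidene)hydrazine (hydrazone, not isolated) | COc1cc(C)c(/C=N/N)c(OC)c1 | intermediate
16 | 1,5-dimethoxy-2,3-dimethylbenzene | COc1cc(OC)c(C)c(C)c1 | intermediate
17 | (2,6-dimethoxy-3,4-dimethylphenyl)lithium (not isolated) | [Li]c1c(OC)cc(C)c(C)c1OC | intermediate
18 | lithium (dimethylamino)(2,6-dimethoxy-3,4-dimethylphenyl)methanolate (racemic, not isolated) | [Li+].COc1cc(C)c(C)c(OC)c1C([O-])N(C)C | intermediate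
19 | 2,6-dimethoxy-3,4-dimethylbenzaldehyde | COc1cc(C)c(C)c(OC)c1C=O | intermediate
20 | 3-bromo-2,6-dimethoxy-4,5-dimethylbenzaldehyde | COc1c(Br)c(C)c(C)c(OC)c1C=O | intermediate
21 | 2-(3-bromo-2,6-dimethoxy-4,5-dimethylphenyl)-1,3-dioxolane | COc1c(Br)c(C)c(C)c(OC)c1C1OCCO1 | intermediate
22 | [3-(1,3-dioxolan-2-yl)-2,4-dimethoxy-5,6-dimethylphenyl]lithium (not isolated) | [Li]c1c(C)c(C)c(OC)c(C2OCCO2)c1OC | intermediate
23 | 3-(1,3-dioxolan-2-yl)-2,4-dimethoxy-5,6-dimethylbenzoic acid (formed as its lithium salt, not isolated) | COc1c(C(=O)O)c(C)c(C)c(OC)c1C1OCCO1 | intermediate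
24 | 3-formyl-2,4-dimethoxy-5,6-dimethylbenzoic acid | O=Cc1c(OC)c(C(=O)O)c(C)c(C)c1OC | intermediate
25 | 3-formyl-2,4-dimethoxy-5,6-dimethylbenzoic trifluoroacetic anhydride (not isolated) | O=Cc1c(OC)c(C(=O)OC(=O)C(F)(F)F)c(C)c(C)c1OC | intermediate
26 | methyl 4-[(3-formyl-2,4-dimethoxy-5,6-dimethylbenzoyl)oxy]-2-methoxy-3,5,6-trimethylbenzoate | COC(=O)c1c(C)c(C)c(OC(=O)c2c(C)c(C)c(OC)c(C=O)c2OC)c(C)c1OC | intermediate
27 | methyl 4-({2,4-bis[(dichloroboranyl)oxy]-3-formyl-5,6-dimethylbenzoyl}oxy)-2-[(dichloroboranyl)oxy]-3,5,6-trimethylbenzoate (not isolated) | COC(=O)c1c(C)c(C)c(OC(=O)c2c(C)c(C)c(OB(Cl)Cl)c(C=O)c2OB(Cl)Cl)c(C)c1OB(Cl)Cl | intermediate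
28 | pseudocyphellarin A, methyl 4-[(3-formyl-2,4-dihydroxy-5,6-dimethylbenzoyl)oxy]-2-hydroxy-3,5,6-trimethylbenzoate | COC(=O)c1c(C)c(C)c(OC(=O)c2c(C)c(C)c(O)c(C=O)c2O)c(C)c1O | target

**Step count**
Total: 13 steps. Longest linear sequence: 7 steps (steps 1, 2, 3, 5, 6, 12, 13; the ring A line, steps 7 to 13, is equally long).

**Steps most likely to fail**

1. Step 5 (proposed new method). The tetrasubstituted pyrone, deactivated by its 4-methoxy group and hindered at both diene termini, may react too slowly. The ynol ether may meanwhile isomerise by 1,3-silyl shift to a silylketene or oligomerise.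
Fallback by known arene chemistry, setting out from 16 and rejoining the route at 28. Lithiation between the methoxy groups as in step 8 and quenching with MeI should give 1,3-dimethoxy-2,4,5-trimethylbenzene F1. NBS in MeCN brominates its only ring C–H to 1-bromo-2,4-dimethoxy-3,5,6-trimethylbenzene F2. Bromine–lithium exchange (n-BuLi, THF, −78 °C) and addition to ClCO2Me gives methyl 2,4-dimethoxy-3,5,6-trimethylbenzoate F3. BBr3 (CH2Cl2, −78 → 0 °C) cleaves both ethers to methyl 2,4-dihydroxy-3,5,6-trimethylbenzoate F4. Its 4-hydroxyl, the one not hydrogen-bonded to the ester, is acylated with 24 under the conditions of step 12 to methyl 4-[(3-formyl-2,4-dimethoxy-5,6-dimethylbenzoyl)oxy]-2-hydroxy-3,5,6-trimethylbenzoate F5. BCl3 as in step 13 then removes the two methyl ethers of ring A to give 28.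

2. Step 13. The ring A C4 methyl ether has only the aldehyde as neighbouring carbonyl, and that carbonyl may already be tied up in the boron chelate of the C2 oxygen, so cleavage may stop at a partly methylated depside. Forcing it may break the acyl–oxygen bond of the depside ester.
Fallback that changes the protecting groups of ring A to benzyl ethers, which cleave without chelation, setting out from 20 and rejoining at 28. BBr3 (CH2Cl2, −78 → 0 °C) gives 3-bromo-2,6-dihydroxy-4,5-dimethylbenzaldehyde F9. BnBr and K2CO3 in DMF give 2,6-bis(benzyloxy)-3-bromo-4,5-dimethylbenzaldehyde F10. Acetalisation as in step 10 gives 2-[2,6-bis(benzyloxy)-3-bromo-4,5-dimethylphenyl]-1,3-dioxolane F11. Bromine–lithium exchange, carboxylation and acidic work-up as in step 11 give 2,4-bis(benzyloxy)-3-formyl-5,6-dimethylbenzoic acid F12. Coupling with 13 as in step 12 gives methyl 4-{[2,4-bis(benzyloxy)-3-formyl-5,6-dimethylbenzoyl]oxy}-2-methoxy-3,5,6-trimethylbenzoate F13. BCl3 at −78 → 0 °C then removes both benzyl ethers and the one ester-flanked methyl ether of ring B to give 28.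

3. Step 12. The formyl group lowers the stability of the acylium ion and may itself add trifluoroacetic anhydride. Capture by the doubly ortho-methylated phenol may then be slower than O-trifluoroacetylation of 13.
Fallback that joins the rings before the formyl group exists and formylates afterwards, setting out from 16 and rejoining at 26. NBS in MeCN should brominate para to a methoxy group to give 1-bromo-2,4-dimethoxy-5,6-dimethylbenzene F6. Bromine–lithium exchange and CO2 give 2,4-dimethoxy-5,6-dimethylbenzoic acid F7, whose more electron-rich acylium ion is coupled with 13 by (CF3CO)2O in toluene to methyl 4-[(2,4-dimethoxy-5,6-dimethylbenzoyl)oxy]-2-methoxy-3,5,6-trimethylbenzoate F8. Rieche formylation (Cl2CHOMe, TiCl4, CH2Cl2, 0 °C) at the only aromatic C–H of F8, between the two methoxy groups of ring A, gives 26.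

**Further compounds**
F1 | step 5 | 1,3-dimethoxy-2,4,5-trimethylbenzene | COc1cc(C)c(C)c(OC)c1C
F2 | step 5 | 1-bromo-2,4-dimethoxy-3,5,6-trimethylbenzene | COc1c(C)c(OC)c(C)c(C)c1Br
F3 | step 5 | methyl 2,4-dimethoxy-3,5,6-trimethylbenzoate | COC(=O)c1c(C)c(C)c(OC)c(C)c1OC
F4 | step 5 | methyl 2,4-dihydroxy-3,5,6-trimethylbenzoate | COC(=O)c1c(C)c(C)c(O)c(C)c1O
F5 | step 5 | methyl 4-[(3-formyl-2,4-dimethoxy-5,6-dimethylbenzoyl)oxy]-2-hydroxy-3,5,6-trimethylbenzoate | COC(=O)c1c(C)c(C)c(OC(=O)c2c(C)c(C)c(OC)c(C=O)c2OC)c(C)c1O
F6 | step 12 | 1-bromo-2,4-dimethoxy-5,6-dimethylbenzene | COc1cc(OC)c(C)c(C)c1Br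
F7 | step 12 | 2,4-dimethoxy-5,6-dimethylbenzoic acid | COc1cc(OC)c(C)c(C)c1C(=O)O
F8 | step 12 | methyl 4-[(2,4-dimethoxy-5,6-dimethylbenzoyl)oxy]-2-methoxy-3,5,6-trimethylbenzoate | COC(=O)c1c(C)c(C)c(OC(=O)c2c(C)c(C)c(OC)cc2OC)c(C)c1OC
F9 | step 13 | 3-bromo-2,6-dihydroxy-4,5-dimethylbenzaldehyde | O=Cc1c(O)c(Br)c(C)c(C)c1O
F10 | step 13 | 2,6-bis(benzyloxy)-3-bromo-4,5-dimethylbenzaldehyde | O=Cc1c(OCc2ccccc2)c(Br)c(C)c(C)c1OCc1ccccc1
F11 | step 13 | 2-[2,6-bis(benzyloxy)-3-bromo-4,5-dimethylphenyl]-1,3-dioxolane | Brc1c(C)c(C)c(OCc2ccccc2)c(C2OCCO2)c1OCc1ccccc1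
F12 | step 13 | 2,4-bis(benzyloxy)-3-formyl-5,6-dimethylbenzoic acid | O=Cc1c(OCc2ccccc2)c(C(=O)O)c(C)c(C)c1OCc1ccccc1
F13 | step 13 | methyl 4-{[2,4-bis(benzyloxy)-3-formyl-5,6-dimethylbenzoyl]oxy}-2-methoxy-3,5,6-trimethylbenzoate | COC(=O)c1c(C)c(C)c(OC(=O)c2c(C)c(C)c(OCc3ccccc3)c(C=O)c2OCc2ccccc2)c(C)c1OC
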